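## Analysis of the target

The target, (4,5-dichloro-1H-pyrrol-2-yl)[2,4-dihydroxy-3-(4-methylpentyl)phenyl]methanone (C17H19Cl2NO3), has two aromatic rings joined through one carbonyl carbon: C1 of a 1,2,3,4-tetrasubstituted benzene and C2 of a 1H-pyrrole. The benzene ring carries hydroxyl groups at C2 and C4 and a saturated 4-methylpentyl chain at C3, between the two oxygens. The pyrrole carries chlorine at C4 and C5 and a free N–H. There is no stereocentre and no double-bond geometry, so the problem is one of regiochemistry and functional-group tolerance. The free resorcinol is easily oxidised and strongly nucleophilic at C5, the pyrrole N–H is acidic, and the two C–Cl bonds must survive every metal-mediated step. The hard points are the two chlorines, which cannot be put in by electrophilic chlorination once the electron-rich resorcinol ring is present, and the formation of a ketone between two electron-rich rings without strong Lewis acids acting on the pyrrole. The strategy rests on the ketone carbon as a one-carbon bridge between benzene C1 and pyrrole C2: each ring can be prepared fully substituted, the benzene as a boronic acid at C1 and the pyrrole as an iodide at C2, and the bridge is supplied as carbon monoxide.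

## Retrosynthetic reasoning

Target 14 is traced back to its fully protected form 13 by cutting the two O–CH3 bonds and the N–CO2tBu bond. The phenols and the N–H would interfere with the organolithium steps and with the base-mediated aryl transfer, so they are masked until the end. The three groups are chosen so that one Lewis-acidic boron halide removes all of them. The forward step has to cleave both aryl methyl ethers, including the one at C4 that has no chelation help from the ketone, without touching the C–Cl bonds.

Ketone 13 is cut at both bonds to the carbonyl carbon, giving iodopyrrole 11, carbon monoxide 12 and boronic acid 8. This is the only junction between the two rings, and cutting here lets each ring arrive with all its substituents: the chlorines are already on 11 and the alkyl chain and both oxygens are already on 8. No Friedel–Crafts acylation and no late chlorination are then needed. The forward reaction is a palladium-catalysed three-component coupling that must engage only the C–I bond of 11 and must take up 12 before the aryl group of 8 is transferred.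

Boronic acid 8 is cut at the C–B bond and traced to bromide 5, through aryllithium 6 and borate complex 7. Halogen–lithium exchange fixes the boron position by the position of bromine, which avoids any competition from benzylic deprotonation next to the two ether oxygens.

Bromide 5 is cut at the C–Br bond to give arene 4. In 4 the positions C4 and C6 are equivalent and are the only ones activated by both methoxy groups, so a single electrophilic bromination can give only one monobromide.

Arene 4 is cut at the bond between ring C2 and the first chain carbon, giving 1,3-dimethoxybenzene 1 and alkyl bromide 2 through aryllithium 3. The position between the two oxygens is the most crowded one for any electrophilic substitution, but it is the unique site of directed lithiation, so the hindered substituent goes in first and by the most selective bond formation available.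

Iodopyrrole 11 is cut at the N–C(O) bond to give the N–H iodopyrrole 10, and 10 is cut at the C–I bond to give the commercial acid 9. Iodine replaces the carboxyl group at the same carbon, so the halogen pattern of 11 is inherited from 9 and no chlorination appears anywhere in the route.

## Alternatives that were turned down

Alternative 1: The benzene ring is built last by a Michael–Claisen annulation. The disconnection cuts the arene bonds C1–C6 and C3–C4. In the forward direction the N-protected pyrrolyl 1,3-diketone A1 would add through its central carbon to methyl acrylate A2, and the chain methylene would then attack the ester to close the cyclohexanedione A3. Dehydrogenation to the resorcinol and removal of the nitrogen protecting group would follow. In its favour, the substitution pattern of the six-membered ring is fixed by construction, and no aryl ether has to be cleaved at the end. Against it, the Claisen closure has to start from the less acidic chain methylene of the Michael adduct, while the more acidic central position can close through oxygen to an enol lactone or trigger retro-Claisen cleavage. A3 is also one oxidation level below the arene, so an extra dehydrogenation is needed in the presence of an electron-rich pyrrole. The diketone A1 itself needs several steps. The substitution pattern it secures is obtained in the chosen route in one lithiation of 1, so the main advantage of a de novo ring is not needed here. Alternative 1 is stronger on avoiding a late ether cleavage; the chosen route offers in exchange two bought rings and a shorter, convergent sequence.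

Alternative 2: The benzene ring is built by a Diels–Alder benzannulation. The disconnection cuts the arene bonds C5–C6 and C1–C2. The bis-silyloxy diene A4, which carries the 4-methylpentyl chain at its C2, would add to the N-tosyl pyrrolyl ynone A5. Aromatisation by loss of the methoxy and silyl groups would give the N-tosyl ketone A6 with both phenols free. In its favour, ring, ketone and both hydroxyl groups appear in one step, the regiochemistry follows from the polarity of diene and ynone, and no O-deprotection is needed. On these points it is stronger than the chosen route. Against it, A4 is a moisture-sensitive diene with a substituent at C2 that disfavours the reactive s-cis conformer and complicates its preparation. A5 is a reactive Michael acceptor that needs its own multi-step synthesis from a dichloropyrrole aldehyde. The tosyl group still has to be removed from a base-sensitive resorcinol ketone. The chosen route instead uses a commodity arene, a commercial pyrrole acid and stable, storable coupling partners.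

Alternative 3: The pyrrole ring is built last. The disconnection cuts the pyrrole bonds N1–C5 and C2–C3. The amino ketone A7 would displace one geminal chloride of trichloroacrolein A8 through nitrogen, and its ketone methylene would then condense with the aldehyde to close and aromatise the pyrrole. This would give the N–H ketone dimethyl ether A9 with both chlorines placed by the reagent. In its favour there is no nitrogen protecting group, no palladium, no carbon monoxide, and only a demethylation after the key step. On protecting-group economy it is stronger than the chosen route. Against it, A7 is an α-amino ketone that self-condenses unless kept as a salt. Its amine can also add to the aldehyde of A8 instead of substituting at the dichlorinated carbon. The ring closure depends on a weakly acidic methylene attacking an aldehyde that has been deactivated as a vinylogous amide. A8 is a toxic polyelectrophile with several competing reactive sites. The chosen route places its risk in a coupling whose elementary steps are well understood, and it buys the dichloropyrrole ring ready-made in 9.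

Key step: step 6

Assumption: the N–H iodopyrrole 10 is taken to be stable enough in cold solution, shielded from light, to be carried straight into step 5 without storage; carbon monoxide is treated as a numbered reactant.

## Route

Step 1
Reactants: 1 1,3-dimethoxybenzene; 2 1-bromo-4-methylpentane
Product: 4 1,3-dimethoxy-2-(4-methylpentyl)benzene, via 2,6-dimethoxyphenyllithium 3 (not isolated)
Conditions: n-BuLi, THF, 0 °C to rt; then 2, rt to 50 °C
Reagents that add atoms: none
Why: Directed ortho-metalation: the C2–H between the two methoxy groups is the most acidic ring proton and is removed by n-BuLi to give 3, which displaces bromide from the unhindered primary bromide 2 (SN2 alkylation of an aryllithium).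

Step 2
Reactants: 4 1,3-dimethoxy-2-(4-methylpentyl)benzene
Product: 5 1-bromo-2,4-dimethoxy-3-(4-methylpentyl)benzene
Conditions: NBS (1.0 equiv), MeCN, 0 °C to rt
Reagents that add atoms: N-bromosuccinimide, O=C1CCC(=O)N1Br
Why: Electrophilic aromatic bromination: C4 and C6 of 4 are equivalent and each is para to one methoxy group and ortho to the other, while C5 is meta to both, so one equivalent of NBS at low temperature should stop at the single monobromide.

Step 3
Reactants: 5 1-bromo-2,4-dimethoxy-3-(4-methylpentyl)benzene
Product: 8 [2,4-dimethoxy-3-(4-methylpentyl)phenyl]boronic acid, via [2,4-dimethoxy-3-(4-methylpentyl)phenyl]lithium 6 (not isolated), via lithium [2,4-dimethoxy-3-(4-methylpentyl)phenyl]tris(propan-2-yloxy)borate 7 (not isolated)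
Conditions: n-BuLi, THF, −78 °C; B(OiPr)3, −78 °C to rt; then 1 M aq. HCl
Reagents that add atoms: triisopropyl borate, CC(C)OB(OC(C)C)OC(C)C; water, O
Why: Lithiation–borylation: bromine–lithium exchange at −78 °C is faster than benzylic or ring deprotonation and gives 6, which adds to the borate to form the ate complex 7; mild acid hydrolysis then releases the boronic acid.

Step 4
Reactants: 9 4,5-dichloro-1H-pyrrole-2-carboxylic acid
Product: 10 2,3-dichloro-5-iodo-1H-pyrrole
Conditions: I2 (1.0 equiv), KI, NaHCO3, H2O/ClCH2CH2Cl, 50 °C, dark
Reagents that add atoms: iodine, II
Why: Iododecarboxylation of a pyrrole-2-carboxylic acid: iodine attacks the carboxylate-bearing α-carbon at the ipso position and the resulting cation loses CO2, so iodine ends exactly where the carboxyl group was; one equivalent of iodine spares the remaining β-CH and the chlorines are untouched.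

Step 5
Reactants: 10 2,3-dichloro-5-iodo-1H-pyrrole
Product: 11 tert-butyl 2,3-dichloro-5-iodopyrrole-1-carboxylate
Conditions: Boc2O, DMAP (10 mol%), MeCN, 0 °C to rt (10 used at once as the dried extract from step 4)
Reagents that add atoms: di-tert-butyl dicarbonate, CC(C)(C)OC(=O)OC(=O)OC(C)(C)C
Why: DMAP-catalysed N-acylation: the N–H of the trihalopyrrole is acidic enough to be acylated despite the two flanking halogens, and the carbamate lowers the electron density of the ring, which should make the iodide storable and ready for oxidative addition.

Step 6
Reactants: 11 tert-butyl 2,3-dichloro-5-iodopyrrole-1-carboxylate; 12 carbon monoxide; 8 [2,4-dimethoxy-3-(4-methylpentyl)phenyl]boronic acid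
Product: 13 tert-butyl 2,3-dichloro-5-[2,4-dimethoxy-3-(4-methylpentyl)benzoyl]pyrrole-1-carboxylate
Conditions: Pd(PPh3)4 (5 mol%), K2CO3, CO (5 bar), anisole, 80 °C
Reagents that add atoms: none
Why: This is a carbonylative Suzuki–Miyaura coupling, and the closest known reaction type is the three-component coupling of aryl and heteroaryl iodides with carbon monoxide and arylboronic acids to diaryl ketones. Zerovalent palladium adds oxidatively to the C–I bond of 11, while the two much stronger C–Cl bonds stay intact, so the chemoselectivity rests on the difference between the halogens. Carbon monoxide then coordinates and inserts into the pyrrolyl–palladium bond to give an acyl complex of divalent palladium. The boronate formed from 8 and K2CO3 transfers its aryl group to this complex, and reductive elimination releases ketone 13 and returns zerovalent palladium. No ring is closed and no stereocentre is formed. The selectivity that the step needs is insertion of carbon monoxide ahead of direct pyrrolyl–aryl coupling, and it is secured in three ways: the ortho-methoxy group of 8, the weak base and the non-polar solvent slow the aryl transfer, the Boc group next to palladium hinders transfer at the pyrrolyl stage more than at the less crowded acyl stage, and the pressure of carbon monoxide speeds up insertion. The Boc group and the chlorines make the pyrrolyl–palladium species less electron-rich than that of a plain pyrrole, which is why the pressure is set above 1 bar. Loss of the Boc group from 13 under the basic conditions would be harmless, since step 7 removes it in any case.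

Step 7
Reactants: 13 tert-butyl 2,3-dichloro-5-[2,4-dimethoxy-3-(4-methylpentyl)benzoyl]pyrrole-1-carboxylate
Product: 14 (4,5-dichloro-1H-pyrrol-2-yl)[2,4-dihydroxy-3-(4-methylpentyl)phenyl]methanone
Conditions: BBr3 (excess), CH2Cl2, −78 °C to rt; then H2O
Reagents that add atoms: none
Why: Lewis-acid cleavage of aryl methyl ethers and of a tert-butyl carbamate: BBr3 binds the ketone, ether and carbamate oxygens, bromide removes the two methyl groups (the C2 one helped by chelation to the ketone) and the tert-butyl group, the carbamic acid loses CO2, and hydrolysis of the aryloxyboron species on work-up frees the resorcinol and the N–H. The ring, complexed by excess BBr3, is deactivated towards alkylation by the tert-butyl fragment, and the C–Cl bonds and the alkyl chain are inert.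

## Compound list

1 | 1,3-dimethoxybenzene | COc1cccc(OC)c1 | starting material
2 | 1-bromo-4-methylpentane | CC(C)CCCBr | starting material
3 | 2,6-dimethoxyphenyllithium | [Li]c1c(OC)cccc1OC | intermediate
4 | 1,3-dimethoxy-2-(4-methylpentyl)benzene | COc1cccc(OC)c1CCCC(C)C | intermediate
5 | 1-bromo-2,4-dimethoxy-3-(4-methylpentyl)benzene | COc1ccc(Br)c(OC)c1CCCC(C)C | intermediate
6 | [2,4-dimethoxy-3-(4-methylpentyl)phenyl]lithium | [Li]c1ccc(OC)c(CCCC(C)C)c1OC | intermediate
7 | lithium [2,4-dimethoxy-3-(4-methylpentyl)phenyl]tris(propan-2-yloxy)borate | [Li+].CC(C)O[B-](OC(C)C)(OC(C)C)c1ccc(OC)c(CCCC(C)C)c1OC | intermediate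
8 | [2,4-dimethoxy-3-(4-methylpentyl)phenyl]boronic acid | COc1ccc(B(O)O)c(OC)c1CCCC(C)C | intermediate
9 | 4,5-dichloro-1H-pyrrole-2-carboxylic acid | OC(=O)c1cc(Cl)c(Cl)[nH]1 | starting material
10 | 2,3-dichloro-5-iodo-1H-pyrrole | Ic1cc(Cl)c(Cl)[nH]1 | intermediate
11 | tert-butyl 2,3-dichloro-5-iodopyrrole-1-carboxylate | CC(C)(C)OC(=O)n1c(I)cc(Cl)c1Cl | intermediate
12 | carbon monoxide | [C-]#[O+] | starting material
13 | tert-butyl 2,3-dichloro-5-[2,4-dimethoxy-3-(4-methylpentyl)benzoyl]pyrrole-1-carboxylate | COc1ccc(C(=O)c2cc(Cl)c(Cl)n2C(=O)OC(C)(C)C)c(OC)c1CCCC(C)C | intermediate
14 | (4,5-dichloro-1H-pyrrol-2-yl)[2,4-dihydroxy-3-(4-methylpentyl)phenyl]methanone | CC(C)CCCc1c(O)ccc(C(=O)c2cc(Cl)c(Cl)[nH]2)c1O | target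

## Step count and least certain steps

Total step count: 7. Longest linear sequence: 5 steps (steps 1, 2, 3, 6 and 7). The pyrrole branch (steps 4 and 5) joins at step 6.

Step 6 (key step). The most likely failure is aryl transfer before carbon monoxide has inserted, which would join the two rings directly without the carbonyl bridge. Protodeboronation of the electron-rich boronic acid and loss of the Boc group from 11 before oxidative addition would both lower conversion further. The fallback builds the same two bonds in separate polar steps and sets out from 5 and 11. Bromide 5 is converted by n-BuLi into aryllithium 6 and quenched with N,N-dimethylformamide to give 2,4-dimethoxy-3-(4-methylpentyl)benzaldehyde F1. Iodide 11 undergoes iodine–magnesium exchange with i-PrMgCl·LiCl in THF at −40 °C to give tert-butyl 2,3-dichloro-5-(chloromagnesio)pyrrole-1-carboxylate F2. F2 adds to F1, and a cold quench, to prevent transfer of the Boc group to the new alkoxide, gives racemic tert-butyl 2,3-dichloro-5-{[2,4-dimethoxy-3-(4-methylpentyl)phenyl](hydroxy)methyl}pyrrole-1-carboxylate F3. Oxidation of this doubly activated carbinol with Dess–Martin periodinane in CH2Cl2 returns to the route at 13.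

Step 4. The N–H trihalopyrrole 10 has no electron-withdrawing group and may decompose by oxidation or oligomerisation before it is protected. Iodination could also continue at the free β-position, or decarboxylation could be incomplete on this chlorine-deactivated ring. The fallback abandons the iodide and forms the ketone by acylation, setting out from 9 and 4. Acid 9 is converted with oxalyl chloride and catalytic N,N-dimethylformamide into 4,5-dichloro-1H-pyrrole-2-carbonyl chloride F4. Friedel–Crafts acylation of arene 4 with F4 and AlCl3 in CH2Cl2 occurs at the same position as the bromination of step 2 and gives (4,5-dichloro-1H-pyrrol-2-yl)[2,4-dimethoxy-3-(4-methylpentyl)phenyl]methanone F5. Partial cleavage of the ortho methyl ether by AlCl3 would do no harm. Treatment of F5 with BBr3 returns to the route at 14.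

Step 7. The C4 methyl ether, which has no chelation help, may be cleaved incompletely. The strongly acidic medium could also lead to alkylation of the ring by the tert-butyl fragment or to protodeacylation of the resorcinol ketone. The fallback moves the demethylation to a robust stage and ends with a mild Brønsted acid, setting out from 5. BBr3 converts 5 into 4-bromo-2-(4-methylpentyl)benzene-1,3-diol F6. Chloromethyl methyl ether and i-Pr2NEt give 1-bromo-2,4-bis(methoxymethoxy)-3-(4-methylpentyl)benzene F7. Lithiation–borylation with aqueous NH4Cl work-up gives [2,4-bis(methoxymethoxy)-3-(4-methylpentyl)phenyl]boronic acid F8. Coupling of F8 with 11 and 12 under the conditions of step 6 gives tert-butyl 5-[2,4-bis(methoxymethoxy)-3-(4-methylpentyl)benzoyl]-2,3-dichloropyrrole-1-carboxylate F9. HCl in methanol removes both acetals and the Boc group and returns to the route at 14.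

Step 3. The electron-rich boronic acid may undergo protodeboronation during the acidic hydrolysis or on purification, and partial dehydration to boroxine would make its stoichiometry in step 6 uncertain. The fallback avoids the organolithium and the free boronic acid and sets out from 5. Miyaura borylation with bis(pinacolato)diboron, PdCl2(dppf) and KOAc in dioxane at 80 °C gives 2-[2,4-dimethoxy-3-(4-methylpentyl)phenyl]-4,4,5,5-tetramethyl-1,3,2-dioxaborolane F10. F10 takes the place of 8 in step 6 and returns to the route at 13.

## Further compounds

F1 | step 6 | 2,4-dimethoxy-3-(4-methylpentyl)benzaldehyde | COc1ccc(C=O)c(OC)c1CCCC(C)C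
F2 | step 6 | tert-butyl 2,3-dichloro-5-(chloromagnesio)pyrrole-1-carboxylate | CC(C)(C)OC(=O)n1c([Mg]Cl)cc(Cl)c1Cl
F3 | step 6 | tert-butyl 2,3-dichloro-5-{[2,4-dimethoxy-3-(4-methylpentyl)phenyl](hydroxy)methyl}pyrrole-1-carboxylate (racemic) | COc1ccc(C(O)c2cc(Cl)c(Cl)n2C(=O)OC(C)(C)C)c(OC)c1CCCC(C)C
F4 | step 4 | 4,5-dichloro-1H-pyrrole-2-carbonyl chloride | O=C(Cl)c1cc(Cl)c(Cl)[nH]1
F5 | step 4 | (4,5-dichloro-1H-pyrrol-2-yl)[2,4-dimethoxy-3-(4-methylpentyl)phenyl]methanone | COc1ccc(C(=O)c2cc(Cl)c(Cl)[nH]2)c(OC)c1CCCC(C)C
F6 | step 7 | 4-bromo-2-(4-methylpentyl)benzene-1,3-diol | CC(C)CCCc1c(O)ccc(Br)c1O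
F7 | step 7 | 1-bromo-2,4-bis(methoxymethoxy)-3-(4-methylpentyl)benzene | COCOc1ccc(Br)c(OCOC)c1CCCC(C)C
F8 | step 7 | [2,4-bis(methoxymethoxy)-3-(4-methylpentyl)phenyl]boronic acid | COCOc1ccc(B(O)O)c(OCOC)c1CCCC(C)C
F9 | step 7 | tert-butyl 5-[2,4-bis(methoxymethoxy)-3-(4-methylpentyl)benzoyl]-2,3-dichloropyrrole-1-carboxylate | COCOc1ccc(C(=O)c2cc(Cl)c(Cl)n2C(=O)OC(C)(C)C)c(OCOC)c1CCCC(C)C
F10 | step 3 | 2-[2,4-dimethoxy-3-(4-methylpentyl)phenyl]-4,4,5,5-tetramethyl-1,3,2-dioxaborolane | COc1ccc(B2OC(C)(C)C(C)(C)O2)c(OC)c1CCCC(C)C
A1 | alternative 1 | 1-[4,5-dichloro-1-{[2-(trimethylsilyl)ethoxy]methyl}pyrrol-2-yl]-8-methylnonane-1,3-dione | CC(C)CCCCC(=O)CC(=O)c1cc(Cl)c(Cl)n1COCC[Si](C)(C)C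
A2 | alternative 1 | methyl acrylate | C=CC(=O)OC
A3 | alternative 1 | 4-[4,5-dichloro-1-{[2-(trimethylsilyl)ethoxy]methyl}pyrrole-2-carbonyl]-2-(4-methylpentyl)cyclohexane-1,3-dione (dienol tautomer) | CC(C)CCCC1=C(O)CCC(C(=O)c2cc(Cl)c(Cl)n2COCC[Si](C)(C)C)=C1O
A4 | alternative 2 | 1-methoxy-2-(4-methylpentyl)-1,3-bis(trimethylsilyloxy)buta-1,3-diene | C=C(O[Si](C)(C)C)C(CCCC(C)C)=C(OC)O[Si](C)(C)C
A5 | alternative 2 | 1-[4,5-dichloro-1-(4-methylbenzenesulfonyl)pyrrol-2-yl]prop-2-yn-1-one | C#CC(=O)c1cc(Cl)c(Cl)n1S(=O)(=O)c1ccc(C)cc1
A6 | alternative 2 | [4,5-dichloro-1-(4-methylbenzenesulfonyl)pyrrol-2-yl][2,4-dihydroxy-3-(4-methylpentyl)phenyl]methanone | CC(C)CCCc1c(O)ccc(C(=O)c2cc(Cl)c(Cl)n2S(=O)(=O)c2ccc(C)cc2)c1O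
A7 | alternative 3 | 2-amino-1-[2,4-dimethoxy-3-(4-methylpentyl)phenyl]ethanone | COc1ccc(C(=O)CN)c(OC)c1CCCC(C)C
A8 | alternative 3 | 2,3,3-trichloroprop-2-enal | O=CC(Cl)=C(Cl)Cl
A9 | alternative 3 | (4,5-dichloro-1H-pyrrol-2-yl)[2,4-dimethoxy-3-(4-methylpentyl)phenyl]methanone | COc1ccc(C(=O)c2cc(Cl)c(Cl)[nH]2)c(OC)c1CCCC(C)C
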